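**Retrosynthetic overview**

1. 15 ⇒ 14: inside the six-membered carbocycle (C3a, C4, C5, C6, C7, C7a) the allyl group on C5 and the C4=C3a bond form a hexa-1,5-diene (CH2=CH–CH2–C5–C4=C3a). A retro-Cope shift moves allyl to C3a, next to the C3 methyl stereocentre, and leaves a cross-conjugated 5-methoxy dienone.
2. 14 ⇒ 11: the C4=C5 bond of that dienone joins an aldehyde-level carbon on C3a (C4, kept as its dimethyl acetal) to the methoxy-bearing α-carbon of the C6 ketone (C5). The carbocycle is therefore closed last, by addition of the C5 silyl dienol ether to the C4 acetal and loss of methanol; ring closure and allyl shift run in one flask.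
3. 11 ⇒ 6: the vinylogous ester comes from the lactone carbonyl (C7a) by methylenation (C7) and C-acylation with methoxyacetyl chloride (C6, C5); the quaternary C3a comes from α-formylation and allylation anti to the C3 methyl group.
4. 6 ⇒ 1: trans-lactone from 3,4-dimethoxybenzaldehyde by enantioselective anti-crotylation (C2, C3), hydroboration and oxidative lactonisation.
5. Order of ring formation: aryl ring (present in 1), oxolane ring O1–C2–C3–C3a–C7a (step 3), carbocycle (step 9).

Key step: step 9

Remark: benzofuran numbering (O1, C2, C3, C3a, C4–C7, C7a) is used for all intermediates; the C7=C7a geometry of 11 and 12 and the C4/C5 configuration of 13 are taken to be of no consequence, since they are equilibrated or erased in step 9.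

**Route**

Step 1
Reactants: 1 3,4-dimethoxybenzaldehyde
Product: 2 (1R,2R)-1-(3,4-dimethoxyphenyl)-2-methylbut-3-en-1-ol
Conditions: but-3-en-2-yl acetate (2 equiv), [Ir(cod)Cl]2 (2.5 mol%), (R)-SEGPHOS (5 mol%), 4-cyano-3-nitrobenzoic acid (10 mol%), Cs2CO3 (20 mol%), i-PrOH (2 equiv), THF, 90 °C
Reagents that add atoms: but-3-en-2-yl acetate, CC(OC(C)=O)C=C
Why: Iridium-catalysed transfer-hydrogenative carbonyl crotylation, in which isopropanol serves as reductant and the (E)-σ-crotyliridium species formed from the allylic acetate should add to the aldehyde through a closed chair-like transition state, giving the anti adduct with C2 and C3 of the target set together as 1R,2R under control of the chiral bisphosphine (the ligand antipode would give the mirror-image series).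

Step 2
Reactants: 2 (1R,2R)-1-(3,4-dimethoxyphenyl)-2-methylbut-3-en-1-ol
Product: 4 (1R,2R)-1-(3,4-dimethoxyphenyl)-2-methylbutane-1,4-diol, via bisborylated adduct 3 (not isolated)
Conditions: 9-BBN (2.2 equiv), THF, 0 °C to rt; then aq. NaOH, H2O2, 0 °C to rt
Reagents that add atoms: hydrogen peroxide, OO
Why: Anti-Markovnikov hydroboration–oxidation of the terminal alkene, the first equivalent of borane being consumed by the carbinol O–H, places the primary hydroxyl on the future C7a without touching either stereocentre.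

Step 3
Reactants: 4 (1R,2R)-1-(3,4-dimethoxyphenyl)-2-methylbutane-1,4-diol
Product: 6 (4R,5R)-5-(3,4-dimethoxyphenyl)-4-methyloxolan-2-one, via lactol 5 (not isolated)
Conditions: TEMPO (0.2 equiv), PhI(OAc)2 (2.5 equiv), CH2Cl2, rt
Reagents that add atoms: none
Why: Oxidative lactonisation: the TEMPO-derived oxoammonium salt oxidises the primary alcohol in preference to the secondary benzylic one, the hydroxy aldehyde closes to lactol 5 and a second oxidation gives the γ-lactone, which forms the oxolane ring with the trans C2/C3 relationship already fixed.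

Step 4
Reactants: 6 (4R,5R)-5-(3,4-dimethoxyphenyl)-4-methyloxolan-2-one
Product: 7 (3Z,4R,5R)-5-(3,4-dimethoxyphenyl)-3-(hydroxymethylidene)-4-methyloxolan-2-one
Conditions: NaH (2 equiv), HCO2Et (5 equiv), EtOH (cat.), THF, 0 °C to rt; aq. HCl work-up
Reagents that add atoms: ethyl formate, CCOC=O
Why: Crossed Claisen condensation (α-formylation) of the lactone enolate with ethyl formate, driven by deprotonation of the β-dicarbonyl product, introduces C4 and makes C3a trigonal.

Step 5
Reactants: 7 (3Z,4R,5R)-5-(3,4-dimethoxyphenyl)-3-(hydroxymethylidene)-4-methyloxolan-2-one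
Product: 8 (3R,4R,5R)-5-(3,4-dimethoxyphenyl)-4-methyl-2-oxo-3-(prop-2-en-1-yl)oxolane-3-carbaldehyde
Conditions: allyl methyl carbonate (1.2 equiv), Pd(PPh3)4 (5 mol%), THF, 0 °C to rt
Reagents that add atoms: allyl methyl carbonate, C=CCOC(=O)OC
Why: Tsuji–Trost allylation under neutral conditions, in which the carbonate supplies π-allylpalladium and its own base, any O-allyl enol ether being returned through ionisation to the C-allylated product, and in which the electrophile should enter the planar C3a anti to the adjacent C3 methyl group, so that the quaternary stereocentre is set with allyl trans to methyl.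

Step 6
Reactants: 8 (3R,4R,5R)-5-(3,4-dimethoxyphenyl)-4-methyl-2-oxo-3-(prop-2-en-1-yl)oxolane-3-carbaldehyde
Product: 9 (3R,4R,5R)-3-(dimethoxymethyl)-5-(3,4-dimethoxyphenyl)-4-methyl-3-(prop-2-en-1-yl)oxolan-2-one
Conditions: HC(OMe)3 (3 equiv), MeOH, PPTS (cat.), 40 °C
Reagents that add atoms: trimethyl orthoformate, COC(OC)OC
Why: Acid-catalysed acetalisation of the non-enolisable aldehyde with the orthoformate as dehydrating agent masks C4 against the titanium reagent and stores it as the electrophile of step 9.

Step 7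
Reactants: 9 (3R,4R,5R)-3-(dimethoxymethyl)-5-(3,4-dimethoxyphenyl)-4-methyl-3-(prop-2-en-1-yl)oxolan-2-one
Product: 10 (3S,4R,5R)-3-(dimethoxymethyl)-5-(3,4-dimethoxyphenyl)-4-methyl-2-methylidene-3-(prop-2-en-1-yl)oxolane
Conditions: Cp2TiMe2 (2.5 equiv), toluene, 65–70 °C, dark; filtration through basic alumina
Reagents that add atoms: dimethyltitanocene (Cp2TiMe2), [CH3-].[CH3-].[Ti+4].c1cc[cH-]c1.c1cc[cH-]c1
Why: Petasis methylenation (carbonyl olefination by the titanium methylidene through an oxatitanacyclobutane) converts the lactone carbonyl into the exocyclic enol ether, which cannot move into the ring because C3a is quaternary, the temperature being kept below the onset of a Cope shift of the 3-allyl-2-methylidene unit.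

Step 8
Reactants: 10 (3S,4R,5R)-3-(dimethoxymethyl)-5-(3,4-dimethoxyphenyl)-4-methyl-2-methylidene-3-(prop-2-en-1-yl)oxolane
Product: 11 (1Z)-1-[(3S,4R,5R)-3-(dimethoxymethyl)-5-(3,4-dimethoxyphenyl)-4-methyl-3-(prop-2-en-1-yl)oxolan-2-ylidene]-3-methoxypropan-2-one (E/Z mixture possible, drawn as Z)
Conditions: MeOCH2COCl (1.5 equiv), pyridine (3 equiv), CH2Cl2, −20 °C to rt
Reagents that add atoms: methoxyacetyl chloride, COCC(=O)Cl
Why: Electrophilic C-acylation of an enol ether by an activated acid chloride (attack of the methylidene carbon C7 on the acylpyridinium ion, oxocarbenium ion at C7a, loss of the C7 proton), the known route from 1,1-disubstituted enol ethers to β-alkoxy enones, installs C6 and the methoxy-bearing C5.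

Step 9
Reactants: 11 (1Z)-1-[(3S,4R,5R)-3-(dimethoxymethyl)-5-(3,4-dimethoxyphenyl)-4-methyl-3-(prop-2-en-1-yl)oxolan-2-ylidene]-3-methoxypropan-2-one
Product: 15 (2R,3R,5S)-2-(3,4-dimethoxyphenyl)-5-methoxy-3-methyl-5-(prop-2-en-1-yl)-2,3-dihydro-1-benzofuran-6(5H)-one, via silyl dienol ether 12 (not isolated), via methoxy ketone 13 (not isolated), via 3a-allyl dienone 14 (not isolated)
Conditions: TMSOTf (1.3 equiv), i-Pr2NEt (1.5 equiv), CH2Cl2, −78 to −20 °C; DBU (2 equiv), −20 °C to rt; solvent change to toluene, 80 °C, stopped as soon as 14 is consumed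
Reagents that add atoms: none
Why: TMSOTf/i-Pr2NEt turns the vinylogous ester into the 1-alkoxy-3-silyloxy diene 12, whose C5 terminus adds to the oxocarbenium ion released from the C4 dimethyl acetal (intramolecular Mukaiyama aldol-type addition to an acetal) to give 13; DBU then expels methanol (E1cB) to the cross-conjugated dienone 14, and warming moves the allyl group from C3a to C5 by a Cope rearrangement, the shift assumed in the biogenesis of 5-allyl-5-methoxy neolignans from their 3a-allyl isomers. The closest known reaction types are the one-pot silyl triflate/amine enol silane formation with Mukaiyama addition to dimethyl acetals and the thermal [3,3] shift of 4-allylcyclohexa-2,5-dienones to 6-allylcyclohexa-2,4-dienones. The six-membered carbocycle (C3a, C4, C5, C6, C7, C7a) closes at C4–C5 in the 6-(enolendo)-exo-trig mode, and because only the C7=C7a isomer with the acyl chain syn to C3a can cyclise while O-silylation lets that bond rotate, both geometric isomers of 11 are funnelled into the ring. The only new stereocentre that survives, C5, is set by the suprafacial course of the ring-bound [3,3] shift: allyl leaves one face of C3a and arrives on the same face of C5, so the C3a configuration fixed in step 5 by the C3 methyl group is copied to C5 (5S), while the C4/C5 centres of 13 are erased. The step needs migration to C5 and not to C7, which the captodative C5 terminus (methoxy and acyl) and the resonance-stabilised, less reactive O1–C7a=C7–C6=O unit should secure, and it needs the sequence to stop at 15, which the relief of strain at the quaternary C3a (a shift expected well below the temperature of retro-Claisen aromatisation) and close monitoring should secure.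

**Compound list**

1 | 3,4-dimethoxybenzaldehyde | O=Cc1ccc(OC)c(OC)c1 | starting material
2 | (1R,2R)-1-(3,4-dimethoxyphenyl)-2-methylbut-3-en-1-ol | O[C@@H](c1ccc(OC)c(OC)c1)[C@H](C)C=C | intermediate
3 | 9-{(3R,4R)-4-[(9-borabicyclo[3.3.1]nonan-9-yl)oxy]-4-(3,4-dimethoxyphenyl)-3-methylbutyl}-9-borabicyclo[3.3.1]nonane (bisborylated adduct) | B1(O[C@@H](c2ccc(OC)c(OC)c2)[C@H](C)CCB2C3CCCC2CCC3)C2CCCC1CCC2 | intermediate (not isolated)
4 | (1R,2R)-1-(3,4-dimethoxyphenyl)-2-methylbutane-1,4-diol | O[C@@H](c1ccc(OC)c(OC)c1)[C@H](C)CCO | intermediate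
5 | (4R,5R)-5-(3,4-dimethoxyphenyl)-4-methyloxolan-2-ol (lactol, both anomers) | OC1O[C@@H](c2ccc(OC)c(OC)c2)[C@H](C)C1 | intermediate (not isolated)
6 | (4R,5R)-5-(3,4-dimethoxyphenyl)-4-methyloxolan-2-one | O=C1O[C@@H](c2ccc(OC)c(OC)c2)[C@H](C)C1 | intermediate
7 | (3Z,4R,5R)-5-(3,4-dimethoxyphenyl)-3-(hydroxymethylidene)-4-methyloxolan-2-one | O=C1O[C@@H](c2ccc(OC)c(OC)c2)[C@H](C)/C1=C/O | intermediate
8 | (3R,4R,5R)-5-(3,4-dimethoxyphenyl)-4-methyl-2-oxo-3-(prop-2-en-1-yl)oxolane-3-carbaldehyde | O=C1O[C@@H](c2ccc(OC)c(OC)c2)[C@H](C)[C@@]1(C=O)CC=C | intermediate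
9 | (3R,4R,5R)-3-(dimethoxymethyl)-5-(3,4-dimethoxyphenyl)-4-methyl-3-(prop-2-en-1-yl)oxolan-2-one | O=C1O[C@@H](c2ccc(OC)c(OC)c2)[C@H](C)[C@@]1(C(OC)OC)CC=C | intermediate
10 | (3S,4R,5R)-3-(dimethoxymethyl)-5-(3,4-dimethoxyphenyl)-4-methyl-2-methylidene-3-(prop-2-en-1-yl)oxolane | C=C1O[C@@H](c2ccc(OC)c(OC)c2)[C@H](C)[C@@]1(C(OC)OC)CC=C | intermediate
11 | (1Z)-1-[(3S,4R,5R)-3-(dimethoxymethyl)-5-(3,4-dimethoxyphenyl)-4-methyl-3-(prop-2-en-1-yl)oxolan-2-ylidene]-3-methoxypropan-2-one | COCC(=O)/C=C1\O[C@@H](c2ccc(OC)c(OC)c2)[C@H](C)[C@@]1(C(OC)OC)CC=C | intermediate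
12 | (3S,4R,5R)-3-(dimethoxymethyl)-5-(3,4-dimethoxyphenyl)-2-[3-methoxy-2-(trimethylsilyloxy)prop-2-en-1-ylidene]-4-methyl-3-(prop-2-en-1-yl)oxolane (double-bond isomers) | COC=C(O[Si](C)(C)C)C=C1O[C@@H](c2ccc(OC)c(OC)c2)[C@H](C)[C@@]1(C(OC)OC)CC=C | intermediate (not isolated)
13 | (2R,3R,3aR)-2-(3,4-dimethoxyphenyl)-4,5-dimethoxy-3-methyl-3a-(prop-2-en-1-yl)-3,3a,4,5-tetrahydro-1-benzofuran-6(2H)-one (C4/C5 mixture) | O=C1C=C2O[C@@H](c3ccc(OC)c(OC)c3)[C@H](C)[C@]2(CC=C)C(OC)C1OC | intermediate (not isolated)
14 | (2R,3R,3aR)-2-(3,4-dimethoxyphenyl)-5-methoxy-3-methyl-3a-(prop-2-en-1-yl)-3,3a-dihydro-1-benzofuran-6(2H)-one | O=C1C=C2O[C@@H](c3ccc(OC)c(OC)c3)[C@H](C)[C@]2(CC=C)C=C1OC | intermediate (not isolated)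
15 | (2R,3R,5S)-2-(3,4-dimethoxyphenyl)-5-methoxy-3-methyl-5-(prop-2-en-1-yl)-2,3-dihydro-1-benzofuran-6(5H)-one | C=CC[C@]1(OC)C=C2C(=CC1=O)O[C@@H](c1ccc(OC)c(OC)c1)[C@@H]2C | target

**Step count and risks**

Total step count: 9. Longest linear sequence: 9 steps (from 1).

Steps most likely to fail:

1. Step 9. The [3,3] shift may not stop at 15: allyl may migrate to C7 and the product then enolise irreversibly to a phenol, or 15 may go on to the aryl allyl ether by retro-Claisen aromatisation. In the silyl triflate stage the benzylic C2–O1 bond may also ionise. The fallback is a different ring-forming reaction that needs neither the Lewis acid nor the 3a-allyl intermediate, at the price of face control at C5. It sets out from lactone 6. Aldol addition of its lithium enolate (LiN(i-Pr)2, THF, −78 °C) to 2-methoxypent-4-enal, followed by dehydration (MsCl, Et3N, then DBU), would give the alkylidene lactone F1. γ-Deprotonation with KN(SiMe3)2 and O-phosphorylation with (PhO)2P(O)Cl would give the dienyl ketene acetal phosphate F2, and Sonogashira coupling with tert-butoxyethyne (Pd(PPh3)4, CuI, Et3N) the ynol ether F3. Warming F3 in toluene (70–80 °C) should expel 2-methylpropene in a retro-ene reaction; the dienylketene F4 so formed closes the carbocycle by 6π-electrocyclisation of its ketene carbon onto the methoxy-bearing diene terminus, and the sequence comes back to the route at 15. No face control is expected in this closure, so the C5 epimer F5 would have to be removed by chromatography.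

2. Step 8. C-acylation of the enol ether may be too slow, so that protonation and hydrolysis of 10 by pyridinium chloride, or ketene formation from the acid chloride, take over. The fallback sets out from enol ether 10: bromination–dehydrobromination (NBS, Et3N, CH2Cl2, −78 °C) would give the bromomethylidene oxolane F6; bromine–lithium exchange (t-BuLi, THF, −78 °C) and acylation of the vinyllithium with N,2-dimethoxy-N-methylacetamide would give 11, where it rejoins the route.

3. Step 7. Methylenation of the neopentyl-type lactone carbonyl, shielded by the quaternary C3a, may stall before the titanium reagent has decomposed. The fallback sets out from lactone 9: MeLi (THF, −78 °C) should add once to give the methyl lactol F7, and dehydration (MsCl, Et3N, 0 °C), which can only go towards the exocyclic position, would give 10, where it rejoins the route.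

Further compounds

F1 | step 9 | (4R,5R)-5-(3,4-dimethoxyphenyl)-3-(2-methoxypent-4-en-1-ylidene)-4-methyloxolan-2-one (isomer mixture) | O=C1O[C@@H](c2ccc(OC)c(OC)c2)[C@H](C)C1=CC(OC)CC=C
F2 | step 9 | (4R,5R)-5-(3,4-dimethoxyphenyl)-3-(2-methoxypenta-1,4-dien-1-yl)-4-methyl-4,5-dihydrofuran-2-yl diphenyl phosphate | C=CCC(OC)=CC1=C(OP(=O)(Oc2ccccc2)Oc2ccccc2)O[C@@H](c2ccc(OC)c(OC)c2)[C@@H]1C
F3 | step 9 | (2R,3R)-5-(tert-butoxyethynyl)-2-(3,4-dimethoxyphenyl)-4-(2-methoxypenta-1,4-dien-1-yl)-3-methyl-2,3-dihydrofuran | C=CCC(OC)=CC1=C(C#COC(C)(C)C)O[C@@H](c2ccc(OC)c(OC)c2)[C@@H]1C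
F4 | step 9 | 2-[(4R,5R)-5-(3,4-dimethoxyphenyl)-3-(2-methoxypenta-1,4-dien-1-yl)-4-methyl-4,5-dihydrofuran-2-yl]ethen-1-one (dienylketene) | C=CCC(OC)=CC1=C(C=C=O)O[C@@H](c2ccc(OC)c(OC)c2)[C@@H]1C
F5 | step 9 | (2R,3R,5R)-2-(3,4-dimethoxyphenyl)-5-methoxy-3-methyl-5-(prop-2-en-1-yl)-2,3-dihydro-1-benzofuran-6(5H)-one (C5 epimer of 15) | C=CC[C@@]1(OC)C=C2C(=CC1=O)O[C@@H](c1ccc(OC)c(OC)c1)[C@@H]2C
F6 | step 8 | (3S,4R,5R)-2-(bromomethylidene)-3-(dimethoxymethyl)-5-(3,4-dimethoxyphenyl)-4-methyl-3-(prop-2-en-1-yl)oxolane (E/Z mixture) | BrC=C1O[C@@H](c2ccc(OC)c(OC)c2)[C@H](C)[C@@]1(C(OC)OC)CC=C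
F7 | step 7 | (3R,4R,5R)-3-(dimethoxymethyl)-5-(3,4-dimethoxyphenyl)-2,4-dimethyl-3-(prop-2-en-1-yl)oxolan-2-ol (both anomers) | CC1(O)O[C@@H](c2ccc(OC)c(OC)c2)[C@H](C)[C@@]1(C(OC)OC)CC=C
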